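**Retrosynthetic overview**
- Last ring: the chromanone closes with dearomatisation, by oxidative C–O coupling of the flavan ring A para position (flavan C8) with the ortho-hydroxyl of the neighbouring 2,4,6-trihydroxybenzoyl group.
- Before that: the dihydrofuran C2–H is set by ketone reduction and acid-promoted ring closure of a 2-aryl-2-hydroxy hemiketal.
- Key disconnection: the flavan C8–C bond and the furan ring come from a [3,3]-sigmatropic rearrangement (oxygen analogue of the Fischer indole synthesis) of an O-aryl oxime ether made from a flavan-7-yloxyamine and a 2-acetoxy-1,3-diketone.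
- Fragments: the aryloxyamine from (+)-epiafzelechin (the only source of chirality, rings A/C bought); the diketone from 2',4',6'-trihydroxyacetophenone and a 4-silyloxybenzoic acid.
- Ring order: flavan (bought), then dihydrofuran, then chromanone. Locants: flavan numbering for the chroman fragment, furo[2,3-h]chromene numbering afterwards (O7–C8–C9 is the new dihydrofuran, C9a is flavan C8).

Assumption: (+)-epiafzelechin and 4-(tert-butyldimethylsilyloxy)benzoic acid are taken as catalogue compounds; TBS = tert-butyldimethylsilyl throughout.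

Step 1
Reactants: 1 (+)-epiafzelechin, (2S,3S)-2-(4-hydroxyphenyl)chromane-3,5,7-triol
Product: 2 (2S,3S)-5,7-bis(TBS-oxy)-2-[4-(TBS-oxy)phenyl]chroman-3-ol
Conditions: TBSCl (3.3 equiv), imidazole, DMF, 0 °C → rt
Reagents that add atoms: TBSCl, CC(C)(C)[Si](C)(C)Cl
Why: Silyl ether formation is much faster at the three phenols than at the hindered axial secondary alcohol, so the tris-aryl ether forms and no stereocentre is touched.

Step 2
Reactants: 2 (2S,3S)-5,7-bis(TBS-oxy)-2-[4-(TBS-oxy)phenyl]chroman-3-ol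
Product: 3 (2S,3S)-5-(TBS-oxy)-2-[4-(TBS-oxy)phenyl]chromane-3,7-diol
Conditions: Cs2CO3 (0.5 equiv), DMF–H2O (10:1), 0 °C, stopped at mono-desilylation, chromatography
Reagents that add atoms: none
Why: Carbonate-mediated hydrolysis of aryl silyl ethers (selective desilylation) should be fastest at the unhindered 7-O ether of the more acidic ring A phenol, since the 5-O ether is shielded by the peri C4 methylene and the 4'-O ether belongs to a less acidic phenol.

Step 3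
Reactants: 3 (2S,3S)-5-(TBS-oxy)-2-[4-(TBS-oxy)phenyl]chromane-3,7-diol
Product: 4 (2S,3S)-7-(aminooxy)-5-(TBS-oxy)-2-[4-(TBS-oxy)phenyl]chroman-3-ol
Conditions: NaH (1.05 equiv), THF–DMF, 0 °C; then O-(2,4-dinitrophenyl)hydroxylamine, 0 °C → rt; used at once
Reagents that add atoms: O-(2,4-dinitrophenyl)hydroxylamine, NOc1ccc(cc1[N+](=O)[O-])[N+](=O)[O-]
Why: The sodium phenoxide attacks the electrophilic nitrogen and expels 2,4-dinitrophenoxide (electrophilic O-amination of a phenoxide), a reaction known for oxygenated phenols, and the stereocentres are not involved.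

Step 4
Reactants: 5 2',4',6'-trihydroxyacetophenone
Product: 6 2',4',6'-tris(TBS-oxy)acetophenone
Conditions: TBSCl (3.6 equiv), imidazole, DMAP (cat.), DMF, 40 °C
Reagents that add atoms: TBSCl, CC(C)(C)[Si](C)(C)Cl
Why: Exhaustive silyl ether formation masks the ortho hydroxyls that would otherwise cyclise the later diketone to a flavone.

Step 5
Reactants: 6 2',4',6'-tris(TBS-oxy)acetophenone; 7 4-(TBS-oxy)benzoic acid
Product: 9 1-[4-(TBS-oxy)phenyl]-3-[2,4,6-tris(TBS-oxy)phenyl]propane-1,3-dione, via 4-(TBS-oxy)benzoyl chloride 8 (not isolated)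
Conditions: 7, (COCl)2, DMF (cat.), CH2Cl2, 0 °C → rt, evaporate; then 6, MgBr2·OEt2, i-Pr2NEt, CH2Cl2, rt
Reagents that add atoms: none
Why: Soft enolisation of the methyl ketone with MgBr2·OEt2 and amine base followed by C-acylation with the acid chloride (crossed Claisen-type acylation) gives the 1,3-diketone.

Step 6
Reactants: 9 1-[4-(TBS-oxy)phenyl]-3-[2,4,6-tris(TBS-oxy)phenyl]propane-1,3-dione
Product: 10 2-acetoxy-1-[4-(TBS-oxy)phenyl]-3-[2,4,6-tris(TBS-oxy)phenyl]propane-1,3-dione (racemic)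
Conditions: PhI(OAc)2 (1.1 equiv), AcOH–CH2Cl2, rt
Reagents that add atoms: PhI(OAc)2, CC(=O)OI(OC(C)=O)c1ccccc1
Why: The diketone enol is acetoxylated at C2 by the hypervalent iodine reagent (α-acetoxylation through an iodonium enolate), which installs the future tertiary oxygen in a form that cannot take part in a semipinacol shift.

Step 7
Reactants: 4 (2S,3S)-7-(aminooxy)-5-(TBS-oxy)-2-[4-(TBS-oxy)phenyl]chroman-3-ol; 10 2-acetoxy-1-[4-(TBS-oxy)phenyl]-3-[2,4,6-tris(TBS-oxy)phenyl]propane-1,3-dione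
Product: 13 (2S,3S)-3,8-dihydroxy-5-(TBS-oxy)-2,8-bis[4-(TBS-oxy)phenyl]-9-[2,4,6-tris(TBS-oxy)benzoyl]-3,4,8,9-tetrahydro-2H-furo[2,3-h]chromen-9-yl acetate (C8/C9 epimer mixture), via O-aryl oxime ether 11 (not isolated), via 8-amino N,O-aminal 12 (not isolated)
Conditions: MsOH (2.0 equiv), 4 Å MS, THF, 45 °C; then H2O–THF, rt
Reagents that add atoms: water, O
Why: Oxime ether formation at the less hindered 4-silyloxyphenyl ketone, tautomerisation to the N-aryloxy enamine and an acid-accelerated [3,3]-sigmatropic rearrangement (oxygen analogue of the Fischer indole synthesis) forge the C9–C9a bond ortho to O7, expected mainly at flavan C8 because C6 is buttressed by the 5-silyloxy group, after which the phenol closes onto the ketimine and water gives the hemiketal; the quaternary C9 centre forms with little bias from the remote flavan centres, so both C9 epimers are carried on.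

Step 8
Reactants: 13 the hemiketal acetate (C8/C9 epimer mixture)
Product: 15 (2S,3S,8S,9S)-3-hydroxy-5-(TBS-oxy)-2,8-bis[4-(TBS-oxy)phenyl]-9-[2,4,6-tris(TBS-oxy)benzoyl]-3,4,8,9-tetrahydro-2H-furo[2,3-h]chromen-9-yl acetate, via ring-opened benzylic alcohol 14 (not isolated)
Conditions: NaBH4, CeCl3·7H2O, MeOH–THF, −40 °C; work-up; then CF3CO2H (2 equiv), CH2Cl2, −20 → 0 °C; SiO2 chromatography (separation of the two diastereomers)
Reagents that add atoms: none
Why: Luche reduction of the ring-opened aryl ketone and acid-promoted 5-exo cyclodehydration through the 4-silyloxybenzylic cation (quinone-methide-type C–O closure) place the C8 aryl group trans to the bulky C9 aroyl group, so C8 is set by C9, and the two diastereomers that differ in the sense of the C8/C9 pair relative to the bought flavan centres (about 1:1 expected) are separated to give the (8S,9S) isomer.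

Step 9
Reactants: 15 the (2S,3S,8S,9S) acetate
Product: 16 (2S,3S,8S,9S)-3,5,9-trihydroxy-2,8-bis(4-hydroxyphenyl)-9-(2,4,6-trihydroxybenzoyl)-3,4,8,9-tetrahydro-2H-furo[2,3-h]chromene
Conditions: K2CO3 (8 equiv), degassed MeOH–THF, 0 °C → rt, argon; AcOH to pH 5
Reagents that add atoms: none
Why: Base-mediated methanolysis cleaves the six aryl silyl ethers and the activated tertiary acetate (desilylation and transesterification) without touching the four stereocentres.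

Step 10
Reactants: 16 the free heptaol
Product: 17 CNP0170480.5 (target): the same skeleton with ring A of the flavan dearomatised to the 5-oxo cyclohexadienone and flavan C8 bonded to the ortho oxygen of the benzoyl ring (new 5,7-dihydroxychroman-4-one ring); flavan C2 (S), C3 (S), dihydrofuran CH(aryl) (S), C(OH) (R), quaternary O,C-substituted carbon (S)
Conditions: PhI(OAc)2 (1.05 equiv), (CF3)2CHOH, −20 → 0 °C
Reagents that add atoms: none
Why: The hypervalent iodine reagent oxidises the most electron-rich phenol (the trioxygenated flavan ring A) and the ortho-hydroxyl of the neighbouring aroyl group traps the para position intramolecularly (oxidative dearomatisation to a para-quinol aryl ether, as in grisan-type phenol coupling), a six-membered closure possible only on the face carrying the aroyl group, so the new quaternary centre is fixed cis-fused by C9.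

**Compound list**
1 | (+)-epiafzelechin, (2S,3S)-2-(4-hydroxyphenyl)chromane-3,5,7-triol | Oc1cc(O)c2C[C@H](O)[C@H](c3ccc(O)cc3)Oc2c1 | starting material
2 | (2S,3S)-5,7-bis(TBS-oxy)-2-[4-(TBS-oxy)phenyl]chroman-3-ol | CC(C)(C)[Si](C)(C)Oc1cc(O[Si](C)(C)C(C)(C)C)c2C[C@H](O)[C@H](c3ccc(O[Si](C)(C)C(C)(C)C)cc3)Oc2c1 | intermediate
3 | (2S,3S)-5-(TBS-oxy)-2-[4-(TBS-oxy)phenyl]chromane-3,7-diol | Oc1cc(O[Si](C)(C)C(C)(C)C)c2C[C@H](O)[C@H](c3ccc(O[Si](C)(C)C(C)(C)C)cc3)Oc2c1 | intermediate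
4 | (2S,3S)-7-(aminooxy)-5-(TBS-oxy)-2-[4-(TBS-oxy)phenyl]chroman-3-ol | NOc1cc(O[Si](C)(C)C(C)(C)C)c2C[C@H](O)[C@H](c3ccc(O[Si](C)(C)C(C)(C)C)cc3)Oc2c1 | intermediate
5 | 2',4',6'-trihydroxyacetophenone | CC(=O)c1c(O)cc(O)cc1O | starting material
6 | 2',4',6'-tris(TBS-oxy)acetophenone | CC(=O)c1c(O[Si](C)(C)C(C)(C)C)cc(O[Si](C)(C)C(C)(C)C)cc1O[Si](C)(C)C(C)(C)C | intermediate
7 | 4-(TBS-oxy)benzoic acid | OC(=O)c1ccc(O[Si](C)(C)C(C)(C)C)cc1 | starting material
8 | 4-(TBS-oxy)benzoyl chloride (not isolated) | ClC(=O)c1ccc(O[Si](C)(C)C(C)(C)C)cc1 | intermediate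
9 | 1-[4-(TBS-oxy)phenyl]-3-[2,4,6-tris(TBS-oxy)phenyl]propane-1,3-dione | O=C(CC(=O)c1c(O[Si](C)(C)C(C)(C)C)cc(O[Si](C)(C)C(C)(C)C)cc1O[Si](C)(C)C(C)(C)C)c1ccc(O[Si](C)(C)C(C)(C)C)cc1 | intermediate
10 | 2-acetoxy-1-[4-(TBS-oxy)phenyl]-3-[2,4,6-tris(TBS-oxy)phenyl]propane-1,3-dione (racemic) | CC(=O)OC(C(=O)c1ccc(O[Si](C)(C)C(C)(C)C)cc1)C(=O)c1c(O[Si](C)(C)C(C)(C)C)cc(O[Si](C)(C)C(C)(C)C)cc1O[Si](C)(C)C(C)(C)C | intermediate
11 | O-[(2S,3S)-flavan-7-yl] oxime ether of 10 at the 4-silyloxyphenyl ketone (not isolated) | CC(=O)OC(C(=O)c1c(O[Si](C)(C)C(C)(C)C)cc(O[Si](C)(C)C(C)(C)C)cc1O[Si](C)(C)C(C)(C)C)C(=NOc1cc(O[Si](C)(C)C(C)(C)C)c2C[C@H](O)[C@H](c3ccc(O[Si](C)(C)C(C)(C)C)cc3)Oc2c1)c1ccc(O[Si](C)(C)C(C)(C)C)cc1 | intermediate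
12 | (2S,3S)-8-amino analogue of 13, the N,O-aminal from rearrangement and ring closure (not isolated; C8/C9 mixture) | CC(C)(C)[Si](C)(C)Oc1cc2OC(N)(c3ccc(O[Si](C)(C)C(C)(C)C)cc3)C(OC(C)=O)(C(=O)c3c(O[Si](C)(C)C(C)(C)C)cc(O[Si](C)(C)C(C)(C)C)cc3O[Si](C)(C)C(C)(C)C)c2c3O[C@@H](c4ccc(O[Si](C)(C)C(C)(C)C)cc4)[C@@H](O)Cc13 | intermediate
13 | (2S,3S)-3,8-dihydroxy-5-(TBS-oxy)-2,8-bis[4-(TBS-oxy)phenyl]-9-[2,4,6-tris(TBS-oxy)benzoyl]-3,4,8,9-tetrahydro-2H-furo[2,3-h]chromen-9-yl acetate (C8/C9 mixture) | CC(C)(C)[Si](C)(C)Oc1cc2OC(O)(c3ccc(O[Si](C)(C)C(C)(C)C)cc3)C(OC(C)=O)(C(=O)c3c(O[Si](C)(C)C(C)(C)C)cc(O[Si](C)(C)C(C)(C)C)cc3O[Si](C)(C)C(C)(C)C)c2c3O[C@@H](c4ccc(O[Si](C)(C)C(C)(C)C)cc4)[C@@H](O)Cc13 | intermediate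
14 | ring-opened benzylic alcohol: flavan C8 bears C(OAc)[CH(OH)(4-TBS-oxyphenyl)][C(=O)-2,4,6-tris(TBS-oxy)phenyl], 7-OH free (not isolated; mixture at the two new carbons) | Oc1cc(O[Si](C)(C)C(C)(C)C)c2C[C@H](O)[C@H](c3ccc(O[Si](C)(C)C(C)(C)C)cc3)Oc2c1C(OC(C)=O)(C(O)c1ccc(O[Si](C)(C)C(C)(C)C)cc1)C(=O)c1c(O[Si](C)(C)C(C)(C)C)cc(O[Si](C)(C)C(C)(C)C)cc1O[Si](C)(C)C(C)(C)C | intermediate
15 | (2S,3S,8S,9S)-3-hydroxy-5-(TBS-oxy)-2,8-bis[4-(TBS-oxy)phenyl]-9-[2,4,6-tris(TBS-oxy)benzoyl]-3,4,8,9-tetrahydro-2H-furo[2,3-h]chromen-9-yl acetate | CC(C)(C)[Si](C)(C)Oc1cc2O[C@@H](c3ccc(O[Si](C)(C)C(C)(C)C)cc3)[C@](OC(C)=O)(C(=O)c3c(O[Si](C)(C)C(C)(C)C)cc(O[Si](C)(C)C(C)(C)C)cc3O[Si](C)(C)C(C)(C)C)c2c3O[C@@H](c4ccc(O[Si](C)(C)C(C)(C)C)cc4)[C@@H](O)Cc13 | intermediate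
16 | (2S,3S,8S,9S)-3,5,9-trihydroxy-2,8-bis(4-hydroxyphenyl)-9-(2,4,6-trihydroxybenzoyl)-3,4,8,9-tetrahydro-2H-furo[2,3-h]chromene | Oc1cc2O[C@@H](c3ccc(O)cc3)[C@](O)(C(=O)c3c(O)cc(O)cc3O)c2c3O[C@@H](c4ccc(O)cc4)[C@@H](O)Cc13 | intermediate
17 | CNP0170480.5 | O=C1C=C2O[C@@H](c3ccc(O)cc3)[C@]3(O)C(=O)c4c(O)cc(O)cc4O[C@]23C2=C1C[C@H](O)[C@H](c1ccc(O)cc1)O2 | target

**Totals and risks**

Total step count: 10. Longest linear sequence: 7 steps (1 → 2 → 3 → 4 → 13 → 15 → 16 → 17; the branch from 5 is equally long).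

The sense of the new C8/C9 pair relative to the flavan is not induced by the bought centres and is obtained by separating diastereomers in step 8. The assignment should be confirmed by NMR and ECD comparison with the natural product.

The three steps most likely to fail:

The selective 7-O-desilylation (step 2) may not distinguish the 7-O ether cleanly from the 5-O and 4'-O ethers. The fallback sets out from 2. NBS in CH2Cl2 at −78 °C brominates flavan C8 to give the 8-bromo tris-silyl ether F1. K2CO3 in MeOH at −20 °C then cleaves only the silyl ether flanked by bromine, because the ortho-bromophenoxide is by far the best leaving group, giving the 8-bromo-7-phenol F2. Bromine–lithium exchange with n-BuLi (3.3 equiv, THF, −78 °C) and a MeOH quench remove the bromine, and the route is rejoined at 3.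

The [3,3]-rearrangement (step 7) may suffer from competing attack at flavan C6, slow formation of the crowded quaternary centre, or acid-induced loss of silyl groups. The fallback sets out from 3 and uses 9. Riley oxidation of 9 (SeO2, dioxane–H2O, 80 °C) gives the vicinal trione F3. Phenol 3 adds through its most nucleophilic free position (flavan C8) to the central carbonyl (Friedel–Crafts hydroxyalkylation, CF3CO2H cat., CH2Cl2, 0 °C) and the 7-hydroxyl closes onto the 4-silyloxyphenyl ketone to give the 9-hydroxy hemiketal F4. Luche reduction gives the ring-opened benzylic alcohol F5, which cyclises with CF3CO2H to the (8S,9S) tertiary alcohol F6 after separation of diastereomers. Methanolysis with K2CO3 in MeOH rejoins the route at 16.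

The oxidative dearomatisation on the unprotected polyphenol (step 10) may be unselective, with the 4-hydroxyphenyl groups or the acylphloroglucinol ring oxidised instead. The fallback sets out from 16. TIPSCl (3.1 equiv) and imidazole in DMF at −20 °C silylate only the three unhindered, non-chelated phenols (both 4-hydroxyphenyl groups and the para hydroxyl of the benzoyl ring) to give the tris-TIPS ether F7. The same PhI(OAc)2 oxidation, now with only the ring A phenol and the chelated ortho-hydroxyls free, gives the tris-TIPS dienone F8. Et3N·3HF in MeCN removes the silyl groups under non-basic conditions, and the route is rejoined at 17.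

Further compounds
F1 | step 2 | (2S,3S)-8-bromo-5,7-bis(TBS-oxy)-2-[4-(TBS-oxy)phenyl]chroman-3-ol | CC(C)(C)[Si](C)(C)Oc1cc(O[Si](C)(C)C(C)(C)C)c2C[C@H](O)[C@H](c3ccc(O[Si](C)(C)C(C)(C)C)cc3)Oc2c1Br
F2 | step 2 | (2S,3S)-8-bromo-5-(TBS-oxy)-2-[4-(TBS-oxy)phenyl]chromane-3,7-diol | Oc1cc(O[Si](C)(C)C(C)(C)C)c2C[C@H](O)[C@H](c3ccc(O[Si](C)(C)C(C)(C)C)cc3)Oc2c1Br
F3 | step 7 | 1-[4-(TBS-oxy)phenyl]-3-[2,4,6-tris(TBS-oxy)phenyl]propane-1,2,3-trione | O=C(C(=O)C(=O)c1c(O[Si](C)(C)C(C)(C)C)cc(O[Si](C)(C)C(C)(C)C)cc1O[Si](C)(C)C(C)(C)C)c1ccc(O[Si](C)(C)C(C)(C)C)cc1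
F4 | step 7 | (2S,3S)-5-(TBS-oxy)-2,8-bis[4-(TBS-oxy)phenyl]-9-[2,4,6-tris(TBS-oxy)benzoyl]-3,4,8,9-tetrahydro-2H-furo[2,3-h]chromene-3,8,9-triol (C8/C9 mixture) | CC(C)(C)[Si](C)(C)Oc1cc2OC(O)(c3ccc(O[Si](C)(C)C(C)(C)C)cc3)C(O)(C(=O)c3c(O[Si](C)(C)C(C)(C)C)cc(O[Si](C)(C)C(C)(C)C)cc3O[Si](C)(C)C(C)(C)C)c2c3O[C@@H](c4ccc(O[Si](C)(C)C(C)(C)C)cc4)[C@@H](O)Cc13
F5 | step 7 | ring-opened benzylic alcohol: flavan C8 bears C(OH)[CH(OH)(4-TBS-oxyphenyl)][C(=O)-2,4,6-tris(TBS-oxy)phenyl], 7-OH free (mixture at the two new carbons) | Oc1cc(O[Si](C)(C)C(C)(C)C)c2C[C@H](O)[C@H](c3ccc(O[Si](C)(C)C(C)(C)C)cc3)Oc2c1C(O)(C(O)c1ccc(O[Si](C)(C)C(C)(C)C)cc1)C(=O)c1c(O[Si](C)(C)C(C)(C)C)cc(O[Si](C)(C)C(C)(C)C)cc1O[Si](C)(C)C(C)(C)C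
F6 | step 7 | (2S,3S,8S,9S)-5-(TBS-oxy)-2,8-bis[4-(TBS-oxy)phenyl]-9-[2,4,6-tris(TBS-oxy)benzoyl]-3,4,8,9-tetrahydro-2H-furo[2,3-h]chromene-3,9-diol | CC(C)(C)[Si](C)(C)Oc1cc2O[C@@H](c3ccc(O[Si](C)(C)C(C)(C)C)cc3)[C@](O)(C(=O)c3c(O[Si](C)(C)C(C)(C)C)cc(O[Si](C)(C)C(C)(C)C)cc3O[Si](C)(C)C(C)(C)C)c2c3O[C@@H](c4ccc(O[Si](C)(C)C(C)(C)C)cc4)[C@@H](O)Cc13
F7 | step 10 | tris-TIPS ether of 16 (both 4-hydroxyphenyl oxygens and the para oxygen of the benzoyl ring silylated) | Oc1cc2O[C@@H](c3ccc(O[Si](C(C)C)(C(C)C)C(C)C)cc3)[C@](O)(C(=O)c3c(O)cc(O[Si](C(C)C)(C(C)C)C(C)C)cc3O)c2c3O[C@@H](c4ccc(O[Si](C(C)C)(C(C)C)C(C)C)cc4)[C@@H](O)Cc13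
F8 | step 10 | tris-TIPS ether of 17 (same three oxygens silylated) | O=C1C=C2O[C@@H](c3ccc(O[Si](C(C)C)(C(C)C)C(C)C)cc3)[C@]3(O)C(=O)c4c(O)cc(O[Si](C(C)C)(C(C)C)C(C)C)cc4O[C@]23C2=C1C[C@H](O)[C@H](c1ccc(O[Si](C(C)C)(C(C)C)C(C)C)cc1)O2
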